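## Retrosynthetic overview
1. Open ring C of the target at O1–C2. This gives the fully unprotected 2',4',6'-trihydroxy-3'-prenylchalcone. In the forward sense, a chalcone-isomerase-type 6-endo-trig oxa-Michael closure on a chiral nickel chelate is the last step. It fixes both C2 (S) and the 8-prenyl rather than 6-prenyl regiochemistry.
2. Disconnect the chalcone at Cα=Cβ into the lithium polyanion of unprotected 3-prenylphloroacetophenone and the ring B aldehyde, with no protecting groups.
3. Disconnect 3-prenylphloroacetophenone into phloroacetophenone and prenyl bromide (aromatic C-prenylation; C3 and C5 are equivalent by symmetry).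
4. Disconnect the ring B aldehyde into 3-bromo-4-methoxybenzaldehyde and 3-methylbut-3-enylzinc bromide (Negishi coupling).
5. Ring order: rings A and B are bought as arenes. Ring C is the only ring made and is closed last.

The ligand's sense of induction in step 4 is not assigned in advance. It is to be checked by circular dichroism (2S-flavanones show a positive band near 330 nm and a negative band near 290 nm). Whichever ligand, from L- or D-pipecolic acid, delivers the 2S product is used.

## Route

Step 1
Reactants: 1 4-bromo-2-methylbut-1-ene; 2 3-bromo-4-methoxybenzaldehyde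
Product: 4 4-methoxy-3-(3-methylbut-3-en-1-yl)benzaldehyde, via homoallylzinc bromide 3 (not isolated)
Conditions: 1 (1.3 equiv), Zn dust (TMSCl-activated), LiCl, THF, 50 °C; then 2, Pd(OAc)2 (1 mol%), SPhos (2-dicyclohexylphosphino-2',6'-dimethoxybiphenyl, 2 mol%), THF, 25 °C
Reagents that add atoms: none
Why: Negishi sp3–sp2 cross-coupling: the primary alkylzinc bromide from LiCl-assisted zinc insertion is too unreactive to add to the free aldehyde, and the bulky electron-rich phosphine on zerovalent palladium makes reductive elimination faster than β-hydride elimination, so the 1,1-disubstituted alkene arrives unisomerised; no stereocenter is formed.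

Step 2
Reactants: 5 1-(2,4,6-trihydroxyphenyl)ethanone (phloroacetophenone); 6 prenyl bromide (1-bromo-3-methylbut-2-ene)
Product: 7 1-[2,4,6-trihydroxy-3-(3-methylbut-2-en-1-yl)phenyl]ethanone
Conditions: 5 (1.5 equiv), KOH (1 equiv per 6), H2O, 0 °C to rt; then dilute HCl, chromatography
Reagents that add atoms: prenyl bromide (compound 6), CC(C)=CCBr
Why: Prenyltransferase-like aromatic C-prenylation (C-alkylation of an ambident phloroglucinol phenolate): in water the oxygens are shielded by hydrogen bonding so the soft allylic bromide is attacked by ring carbon, C3 and C5 are equivalent so only one mono-C-prenyl isomer can form, and the excess of cheap 5 limits double prenylation; no stereocenter is formed.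

Step 3
Reactants: 7 1-[2,4,6-trihydroxy-3-(3-methylbut-2-en-1-yl)phenyl]ethanone; 4 4-methoxy-3-(3-methylbut-3-en-1-yl)benzaldehyde
Product: 10 (2E)-3-[4-methoxy-3-(3-methylbut-3-en-1-yl)phenyl]-1-[2,4,6-trihydroxy-3-(3-methylbut-2-en-1-yl)phenyl]prop-2-en-1-one, via tetralithio polyanion 8 (not isolated), via lithium aldolate 9 (not isolated)
Conditions: 7 (azeotropically dried), LiN(SiMe3)2 (4.3 equiv), THF, −78 to −10 °C; 4 (1.05 equiv), −78 °C to rt, 16 h; inverse quench into ice-cold 1 N HCl, rapid extraction, crystallisation, used at once
Reagents that add atoms: none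
Why: Claisen–Schmidt aldol condensation through a preformed lithium polyanion: the amide base irreversibly ionises the three phenols and the acetyl group (the same kind of polyanion that is C-acylated in direct flavone syntheses from unprotected polyhydroxyacetophenones), so the enolate is fully present instead of being suppressed as under hydroxide equilibrium, it adds to the non-enolisable aldehyde, E1cB loss of LiOH on warming gives the thermodynamic E-enone, the polyanionic chalcone cannot ring-close, and the cold acid quench passes quickly through the neutral pH range where racemic closure would start; the carbinol center of 9 is lost again.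

Step 4
Reactants: 10 (2E)-3-[4-methoxy-3-(3-methylbut-3-en-1-yl)phenyl]-1-[2,4,6-trihydroxy-3-(3-methylbut-2-en-1-yl)phenyl]prop-2-en-1-one
Product: 11 (2S)-5,7-dihydroxy-2-[4-methoxy-3-(3-methylbut-3-en-1-yl)phenyl]-8-(3-methylbut-2-en-1-yl)-2,3-dihydro-4H-chromen-4-one
Conditions: Ni(acac)2 (10 mol%), ligand PiPr2 (propane-1,3-diyl-bridged bis-N-oxide of N-(2,6-diisopropylphenyl)pipecolamide, 11 mol%, the enantiomer that gives the 2S product), 4 Å MS, anisole/THF 5:1, 0 °C, 48 h; 5% aq. citric acid; chromatography with 0.1% AcOH, recrystallisation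
Reagents that add atoms: none
Why: Proposed new method: this is a small-molecule mimic of chalcone isomerase (6-endo-trig intramolecular oxa-Michael addition) in which the native 6'-OH/C=O pair of 10 displaces one acetylacetonate and binds as a bidentate acylphenolate to the two free cis sites of the octahedral divalent nickel/N,N'-dioxide complex; binding through O-2' is disfavoured because the 3'-prenyl group would be pressed into the ligand sphere (as a 3-substituent is in salicylaldiminato complexes), so the carbonyl oxygen is locked syn to O-6' and only the hydroxyl next to the prenyl group can reach C-β, which gives the 8-prenyl skeleton; the released acetylacetonate serves as general base for that hydroxyl, and one 2,6-diisopropylanilide arm blocks one half-space, so the styryl arm can rotate out of the chelate plane only to the open side and O-2' adds to the Si face of C-β, setting 2S; acetylacetone then protonates the nickel enolate and fresh 10 displaces the product, with low temperature and an acidic work-up suppressing the reverse ring opening; the closest known reaction types are the N,N'-dioxide/divalent nickel catalysed enantioselective oxa-Michael closure of 2'-hydroxychalcones activated by an α-tert-butoxycarbonyl group (two-point 1,3-dicarbonyl binding) and the two-point binding of peri-hydroxy enones such as juglone to chiral binaphthol boron Lewis acids in Diels–Alder reactions.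

## Compound list
1 | 4-bromo-2-methylbut-1-ene | C=C(C)CCBr | starting material
2 | 3-bromo-4-methoxybenzaldehyde | COc1ccc(C=O)cc1Br | starting material
3 | (3-methylbut-3-en-1-yl)zinc bromide, not isolated | C=C(C)CC[Zn]Br | intermediate
4 | 4-methoxy-3-(3-methylbut-3-en-1-yl)benzaldehyde | C=C(C)CCc1cc(C=O)ccc1OC | intermediate
5 | 1-(2,4,6-trihydroxyphenyl)ethanone | CC(=O)c1c(O)cc(O)cc1O | starting material
6 | prenyl bromide (1-bromo-3-methylbut-2-ene) | CC(C)=CCBr | starting material
7 | 1-[2,4,6-trihydroxy-3-(3-methylbut-2-en-1-yl)phenyl]ethanone | CC(=O)c1c(O)cc(O)c(CC=C(C)C)c1O | intermediate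
8 | tetralithium salt of 7 (three phenolates plus enolate), not isolated | [Li+].[Li+].[Li+].[Li+].C=C([O-])c1c([O-])cc([O-])c(CC=C(C)C)c1[O-] | intermediate
9 | tetralithium aldolate from 8 and 4 (racemic at the carbinol carbon), not isolated | [Li+].[Li+].[Li+].[Li+].C=C(C)CCc1cc(C([O-])CC(=O)c2c([O-])cc([O-])c(CC=C(C)C)c2[O-])ccc1OC | intermediate
10 | (2E)-3-[4-methoxy-3-(3-methylbut-3-en-1-yl)phenyl]-1-[2,4,6-trihydroxy-3-(3-methylbut-2-en-1-yl)phenyl]prop-2-en-1-one | C=C(C)CCc1cc(/C=C/C(=O)c2c(O)cc(O)c(CC=C(C)C)c2O)ccc1OC | intermediate
11 | (2S)-5,7-dihydroxy-2-[4-methoxy-3-(3-methylbut-3-en-1-yl)phenyl]-8-(3-methylbut-2-en-1-yl)-2,3-dihydro-4H-chromen-4-one | C=C(C)CCc1cc([C@@H]2CC(=O)c3c(O)cc(O)c(CC=C(C)C)c3O2)ccc1OC | target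

## Step count and risks
Total step count: 4.
Longest linear sequence: 3 (5 → 7 → 10 → 11, or 1/2 → 4 → 10 → 11).

**Most likely to fail: step 4.**
- Turnover on a free triphenol is untested.
- The uncatalysed closure of such chalcones leans toward the 6-prenyl series.
- Reversible ring opening could erode both the regiochemical and the enantiomeric purity.

The fallback replaces catalyst control by substrate control plus resolution. It sets out from 7. MOMCl (2.2 equiv) and iPr2NEt in CH2Cl2 etherify the 4-OH and the less hindered 6-OH, giving 1-[2-hydroxy-4,6-bis(methoxymethoxy)-3-(3-methylbut-2-en-1-yl)phenyl]ethanone F1. Classical KOH/EtOH condensation with 4 gives the 4',6'-bis(methoxymethyl) chalcone F2. In it only the hydroxyl next to the prenyl group is free, so only the 8-prenyl skeleton can form. NaOAc in refluxing EtOH closes it to the racemic 5,7-bis(methoxymethoxy)flavanone F3. Preparative HPLC on an amylose tris(3,5-dimethylphenylcarbamate) phase delivers the (2S)-bis(methoxymethoxy)flavanone F4. The (2R)-bis(methoxymethoxy)flavanone F5 is re-opened to F2 with KOH and recycled. Brief treatment of F4 with HCl in MeOH at 40 °C removes both acetals, and the fallback comes back to the route at 11.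

**Second: step 3.**
- The tetra-anion may be poorly soluble.
- Elimination may be incomplete.
- Racemic ring closure may begin during the quench.

The fallback exchanges the polyanion for full protection. It sets out from 7. NaH and MOMCl in DMF give 1-[2,4,6-tris(methoxymethoxy)-3-(3-methylbut-2-en-1-yl)phenyl]ethanone F6. KOH/EtOH condensation with 4 gives the 2',4',6'-tris(methoxymethyl) chalcone F7. Closely monitored HCl/MeOH at rt then frees the three phenols before ring closure sets in. The fallback comes back to the route at 10.

**Third: step 2.**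
- O-alkylation and double or geminal C-prenylation compete, so the yield is modest.

The fallback replaces direct C-alkylation by O-alkylation followed by rearrangement. It sets out from 5. Mitsunobu etherification with 3-methylbut-2-en-1-ol (PPh3, DIAD, THF, 0 °C) reacts only at the non-chelated and most acidic 4-OH. It gives 1-[2,6-dihydroxy-4-(3-methylbut-2-en-1-yloxy)phenyl]ethanone F8. Bi(OTf)3 (5 mol%) in CH2Cl2 at 0 °C then induces the [1,3] O-to-C prenyl shift to one of the two equivalent ortho carbons, the para position being blocked by the acetyl group. The fallback comes back to the route at 7.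

## Further compounds
F1 | step 4 | 1-[2-hydroxy-4,6-bis(methoxymethoxy)-3-(3-methylbut-2-en-1-yl)phenyl]ethanone | CC(=O)c1c(O)c(CC=C(C)C)c(OCOC)cc1OCOC
F2 | step 4 | (2E)-1-[2-hydroxy-4,6-bis(methoxymethoxy)-3-(3-methylbut-2-en-1-yl)phenyl]-3-[4-methoxy-3-(3-methylbut-3-en-1-yl)phenyl]prop-2-en-1-one | C=C(C)CCc1cc(/C=C/C(=O)c2c(O)c(CC=C(C)C)c(OCOC)cc2OCOC)ccc1OC
F3 | step 4 | racemic 5,7-bis(methoxymethoxy)-2-[4-methoxy-3-(3-methylbut-3-en-1-yl)phenyl]-8-(3-methylbut-2-en-1-yl)chroman-4-one | C=C(C)CCc1cc(C2CC(=O)c3c(OCOC)cc(OCOC)c(CC=C(C)C)c3O2)ccc1OC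
F4 | step 4 | (2S)-5,7-bis(methoxymethoxy)-2-[4-methoxy-3-(3-methylbut-3-en-1-yl)phenyl]-8-(3-methylbut-2-en-1-yl)chroman-4-one | C=C(C)CCc1cc([C@@H]2CC(=O)c3c(OCOC)cc(OCOC)c(CC=C(C)C)c3O2)ccc1OC
F5 | step 4 | (2R)-5,7-bis(methoxymethoxy)-2-[4-methoxy-3-(3-methylbut-3-en-1-yl)phenyl]-8-(3-methylbut-2-en-1-yl)chroman-4-one | C=C(C)CCc1cc([C@H]2CC(=O)c3c(OCOC)cc(OCOC)c(CC=C(C)C)c3O2)ccc1OC
F6 | step 3 | 1-[2,4,6-tris(methoxymethoxy)-3-(3-methylbut-2-en-1-yl)phenyl]ethanone | CC(=O)c1c(OCOC)c(CC=C(C)C)c(OCOC)cc1OCOC
F7 | step 3 | (2E)-3-[4-methoxy-3-(3-methylbut-3-en-1-yl)phenyl]-1-[2,4,6-tris(methoxymethoxy)-3-(3-methylbut-2-en-1-yl)phenyl]prop-2-en-1-one | C=C(C)CCc1cc(/C=C/C(=O)c2c(OCOC)c(CC=C(C)C)c(OCOC)cc2OCOC)ccc1OC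
F8 | step 2 | 1-[2,6-dihydroxy-4-(3-methylbut-2-en-1-yloxy)phenyl]ethanone | CC(=O)c1c(O)cc(OCC=C(C)C)cc1O
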